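The target at the end of a flask can be read as the target made times the share of it still standing.

| flask | starting material | second substrate | enzyme | remark | time |
|---|---|---|---|---|---|
| birch | 31 mM | 116 mM | 5.8 µM | run made earlier |  |
| elm | 68 mM | 116 mM | 5.8 µM | run made earlier |  |
| alder | 120 mM | 116 mM | 5.8 µM | run made earlier |  |
| winter | 30 mM | 116 mM | 5.8 µM |  | 5.0 h |
| midnight | 40 mM | 116 mM | 5.8 µM |  | 5.0 h |
| summer | 60 mM | 116 mM | 5.8 µM |  | 5.0 h |
| noon | 100 mM | 116 mM | 5.8 µM |  | 5.0 h |
| spring | 150 mM | 116 mM | 5.8 µM |  | 5.0 h |

| run | time / h | target / % | starting material / % |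
|---|---|---|---|
| birch | 0.250 | 2.3 | 97.0 |
| birch | 0.500 | 2.2 | 96.0 |
| birch | 1.00 | 6.4 | 90.4 |
| birch | 2.00 | 14.2 | 82.5 |
| birch | 4.00 | 23.2 | 63.0 |
| elm | 0.667 | 3.3 | 96.3 |
| elm | 1.33 | 6.2 | 92.4 |
| elm | 2.00 | 5.9 | 86.0 |
| elm | 3.00 | 10.5 | 80.6 |
| elm | 4.00 | 12.3 | 73.3 |
| alder | 0.333 | 2.2 | 99.6 |
| alder | 0.833 | 4.3 | 97.7 |
| alder | 1.50 | 4.7 | 94.8 |
| alder | 2.50 | 2.2 | 88.6 |
| alder | 4.00 | 5.8 | 79.8 |

(each reading ± 1 percentage point)

- [target] at the end for winter, midnight, summer, noon, spring, in this order
- the course of these numbers from the first flask to the last (rises all the way / falls, then rises / falls all the way / rises, then falls / hardly changes)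

- the numbers in the tables scatter with a standard deviation of 1 percentage point
- "hardly changes" means that all values lie within two and a half points (for a concentration: within two and a half percent of the largest)

1. Making. In the elm run at 4.00 h, 14.4% of the charge is neither starting material nor target, and this gap opens late. My assumption is that each lost target takes one starting material with it, so the gap holds 2 units per loss. The target made is then the mean of starting material gone and target found. Over the runs this gives a making rate v of 2.33 mM h⁻¹ in birch, 3.32 mM h⁻¹ in elm and 3.90 mM h⁻¹ in alder.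

2. Lifetime. The elm run loses 4.90 mM of target while holding about 4.18 mM on average. Read from these scattered values, a target in the elm run lasts about τ = 3.42 h at a mean starting material of 58.9 mM. I take the loss as pseudo-first-order in target, with its rate proportional to starting material. A flask with mean starting material S then lives through L lifetimes in its time t, where L = (t/τ)·(S/58.9 mM). S is taken as the charge less what making uses by mid-run.

3. Both ends. At small L the target is v·t. At large L it stands near the steady state v·τ·(58.9 mM/S). Joining them gives f = (1 − e^(−L))/L, the kept share: the part of the target made that still stands at the end.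

4. Numbers. Spring, with alder's v, has L = 3.48, so f = 27.8% and the target ends at 5.43 mM. Winter, with birch's v, has L = 0.600, so f = 75.2% and the target ends at 8.77 mM. Summer, with elm's v, has L = 1.28 and ends at 9.33 mM. My row therefore rises, then falls.

5. Forecast. The forecast puts the flasks at 7.9 mM, 9 mM, 9.4 mM, 8.2 mM and 6.6 mM, a row that rises, then falls with “a shallow maximum”, so it stands lower than my reckoning in winter and higher in spring.

6. Result. The flasks end at 8.50 mM, 8.83 mM, 8.48 mM, 6.81 mM and 5.06 mM; the row rises, then falls.

    starting material + enzyme ⇌ starting complex (K = 35.0 L mol⁻¹, k = 1000 L mol⁻¹ s⁻¹)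
    ternary complex → enzyme + target (k = 0.790 s⁻¹)
    second substrate + starting complex ⇌ ternary complex (K = 3.30 L mol⁻¹, k = 340 L mol⁻¹ s⁻¹)
    2 starting material → homo dimer (k = 2.60 × 10⁻⁶ L mol⁻¹ s⁻¹)
    starting material + target → side product (k = 0.00150 L mol⁻¹ s⁻¹)

The largest single effect on the end target is the undoing of ternary complex into second substrate + starting complex, in spring  and in winter : without it spring ends at 37.3 mM and winter at 27.0 mM. The loss that f counts, the reaction of starting material + target to side product, is a part of what holds the spring target down. The spring run without it ends at 18.5 mM against 5.06 mM, a kept share of 27.4%, where f gave 27.8%. For winter f gave 75.2%, and there the same reaction is again a part: the winter run without it ends at 11.5 mM against 8.50 mM, a kept share of 73.9%.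

The numbers in the tables are simulated from invented constants.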